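At 40 min two new flasks are read, north and south-east, and what counts in that reading is how the target peak stands against the isomer peak.

| flask | substrate | partner | protic impurity | temperature | remark | time |
|---|---|---|---|---|---|---|
| alder | 0.50 M | 0.30 M | 0.25 M | 48 °C | run made earlier |  |
| oak | 0.50 M | 0.68 M | 0.25 M | 64 °C | run made earlier |  |
| cedar | 0.75 M | 0.45 M | 0.25 M | 48 °C | run made earlier |  |
| north | 0.50 M | 0.450 M | 0.250 M | 40 °C |  | 40 min |
| south-east | 0.50 M | 0.450 M | 0.250 M | 70 °C |  | 40 min |
- alder (time / min: target / %, isomer of the product / %, substrate / %): 6.00: 2.6, 0, 80.1; 12.0: 6.5, 1.4, 71.6; 20.0: 11.1, 5.0, 66.2; 25.0: 12.2, 6.0, 64.3; 30.0: 13.1, 8.8, 63.1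
- oak (time / min: target / %, isomer of the product / %, substrate / %): 2.00: 6.4, 0.8, 65.7; 4.00: 13.7, 5.4, 49.9; 6.00: 19.3, 11.0, 40.9; 8.00: 22.1, 16.7, 35.7; 10.0: 25.3, 21.9, 31.7
- cedar (time / min: target / %, isomer of the product / %, substrate / %): 2.50: 0.4, 0.2, 85.7; 5.00: 2.4, 0.5, 77.1; 10.0: 7.1, 1.3, 67.3; 15.0: 10.5, 3.2, 62.2; 30.0: 15.8, 10.3, 57.4

(scatter of a reading: 0.3 percentage points)
- what was read earlier has a scatter of 0.3 percentage points, one standard deviation
- which flask leads in share of target in all that became target or isomer of the product ("all alike" within 1.5 percentage points) (north / south-east / all alike)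
- share of target in all that became target or isomer of the product, north
- share of target in all that became target or isomer of the product, south-east

**Which peak comes first?** Target: at 6.00 min the alder run reads 2.6% target and 0% isomer. So I take isomer to grow out of target.

**How fast?** With one constant, isomer at a reading equals that constant times the area under the target curve, both as fractions of the charge. Alder gives 0.0388 /min. Cedar, at the same temperature with other charges, gives 0.0383 /min. Oak, up to 4.00 min, reads 0.204 /min.

**But north is colder than any run?** Yes. I assume one factor per degree; the gap from 48 °C down to 40 °C is 0.5 of the gap from 48 °C up to 64 °C, which gives 0.0169 /min.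

**What do you carry?** The isomer clock: forward constant times time of reading. For north it stands at 0.676.

**And the share?** If target arrives steadily, the average part has waited for part of the run, and the first round makes isomer 33.8% of what arrived. Put that back: the target was thinning meanwhile, which takes 7.62% off the isomer. North's share is then 73.8%.

**South-east?** Oak's constant over 40 min already gives a clock of 8.16, far above north's, so the reckoning fails there. Oak's share was still falling at 53.6%, and I place south-east below that. My reckoning puts north ahead, under kinetic control.

The forecast also names north, with 75%, higher than my figure, and 44% for south-east: “This relies on reversibility, which is inferred.”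

    substrate + partner ⇌ intermediate (K = 16.0 /M, k = 0.00170 /M/s, Ea = 51.0 kJ/mol, ΔH = 29.0 kJ/mol)
    intermediate ⇌ target + released group (K = 0.300 M, k = 3.50 × 10⁻⁴ /s, Ea = 87.0 kJ/mol, ΔH = −49.0 kJ/mol)
    partner + protic impurity → quenched reagent (k = 0.00110 /M/s, Ea = 73.0 kJ/mol)
    target ⇌ isomer of the product (K = 4.60, k = 2.80 × 10⁻⁴ /s, Ea = 100 kJ/mol, ΔH = −46.0 kJ/mol)
    released group → by-product carried off (k = 9.70 × 10⁻⁴ /s, Ea = 100 kJ/mol)
    (constants at 40 °C)

North gives 76.2% and south-east 50.5%, so north leads and the forecast's south-east figure stands 6.5 percentage points low. South-east's share still reads 50.5% at 400 min. North's clock of 0.676 gave 73.8%, lower than the flask's value. The flask like north with 1.1 M of partner keeps the temperature and time, so it has the same clock and the same reckoned 73.8%; it reads 75.0%, with target at 28.6% against north's 16.4%.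

(The numbers in the tables are simulated on assumed constants; the scatter is artificial.)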